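**Retrosynthetic overview**

1. Numbering (eremophilane): ring A = C1–C5 + C10, ring B = C5–C10. C14 is the angular methyl on C5, C15 the ester carbon on C4, and C11–C13 the propanoate side chain on C7. "Methyl face" means the face that carries C14.
2. Endgame disconnections: the C3–O angelate (acylation), C10–H (hydrogenation of C9=C10 from the methyl face) and C3–H (hydride addition to a C3 ketone). These lead back to a cross-conjugated C6=C7/C9=C10 dienone that is also a C3/C15 β-keto ester.
3. Key disconnection C4–C5. In ring B the C8 carbonyl is para (1,4) to the quaternary C5, and C6=C7 already carries the side chain, so ring B is a dearomatised 2,4,5-trisubstituted phenol. C4 lies between C3–O and C15 and is the α-carbon of a β-keto ester, so the C4 enol can be joined oxidatively to the para carbon of the phenol.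
4. The flat precursor comes from 3-bromo-4-methylphenol. C7–C11 is made by an auxiliary-controlled α-arylation that sets C11. C10–C1 is made by Heck arylation of an allylic alcohol, which delivers the whole β-keto ester arm.
5. Ring order: ring B is bought as the arene, and ring A is closed in the key step.

Key step: step 10

Assumption: the sense of induction of the (+)-8-phenylmenthyl ester is taken from the usual shielding model for metal-chelated 8-phenylmenthyl dicarbonyl esters, in which the phenyl ring lies over the C4-Re face. Both enantiomers of 8-phenylmenthol are treated as commercial.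

**Step 1**
Reactants: 1 3-bromo-4-methylphenol
Product: 2 5-bromo-2-iodo-4-methylphenol
Conditions: NIS, TsOH·H2O (10 mol %), MeCN, 0 °C to rt
Reagents that add atoms: N-iodosuccinimide, O=C1CCC(=O)N1I
Why: Electrophilic aromatic iodination in which OH directs ortho, the para position is blocked by methyl, and the ortho position next to bromine is hindered, so iodine should enter at the future C7, para to bromine.

**Step 2**
Reactants: 2 5-bromo-2-iodo-4-methylphenol
Product: 3 1-(benzyloxy)-5-bromo-2-iodo-4-methylbenzene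
Conditions: BnBr, K2CO3, DMF, rt
Reagents that add atoms: benzyl bromide, BrCc1ccccc1
Why: Williamson ether synthesis, where the benzyl ether prevents lactonisation onto the later ortho ester (which would make C11 labile) and is removable by neutral hydrogenolysis.

**Step 3**
Reactants: 4 (S)-4-benzyl-3-propanoyl-1,3-oxazolidin-2-one
Product: 5 (S)-4-benzyl-3-[(Z)-1-(trimethylsilyloxy)prop-1-enyl]-1,3-oxazolidin-2-one
Conditions: TMSOTf, Et3N, CH2Cl2, 0 °C to rt
Reagents that add atoms: trimethylsilyl triflate, C[Si](C)(C)OS(=O)(=O)C(F)(F)F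
Why: Soft enolisation with O-silylation of the imide, which should give the Z silyl ketene N,O-acetal because A1,3 strain with the auxiliary disfavours the E isomer.

**Step 4**
Reactants: 3 1-(benzyloxy)-5-bromo-2-iodo-4-methylbenzene; 5 (S)-4-benzyl-3-[(Z)-1-(trimethylsilyloxy)prop-1-enyl]-1,3-oxazolidin-2-one
Product: 7 (S)-4-benzyl-3-{(S)-2-[2-(benzyloxy)-4-bromo-5-methylphenyl]propanoyl}-1,3-oxazolidin-2-one, via zinc enolate 6 (not isolated)
Conditions: Pd(dba)2 (5 mol %), P(t-Bu)3 (10 mol %), ZnF2 (0.5 equiv), DMF, 60 °C, 5 as limiting component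
Reagents that add atoms: none
Why: Palladium-catalysed α-arylation of an imide silyl enolate, in which oxidative addition at C–I outruns C–Br, the fluoride-released zinc enolate transmetalates, and C–C bond formation on the enolate Re face, directed by the (S)-auxiliary, sets C11 as S under conditions too mild for epimerisation.

**Step 5**
Reactants: 7 (S)-4-benzyl-3-{(S)-2-[2-(benzyloxy)-4-bromo-5-methylphenyl]propanoyl}-1,3-oxazolidin-2-one
Product: 8 methyl (S)-2-[2-(benzyloxy)-4-bromo-5-methylphenyl]propanoate
Conditions: Yb(OTf)3 (10 mol %), MeOH, 40 °C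
Reagents that add atoms: methanol, CO
Why: Lewis-acid-catalysed methanolysis of an N-acyl oxazolidinone, where chelation activates the exocyclic carbonyl so that neutral methanol cleaves it without base and the α-aryl centre C11 is kept.

**Step 6**
Reactants: 9 (+)-8-phenylmenthol
Product: 10 (+)-8-phenylmenthyl acetate
Conditions: Ac2O, DMAP (cat), pyridine, rt
Reagents that add atoms: acetic anhydride, CC(=O)OC(C)=O
Why: DMAP-catalysed acylation of a secondary alcohol that touches no stereocentre.

**Step 7**
Reactants: 10 (+)-8-phenylmenthyl acetate; 11 acrolein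
Product: 13 (+)-8-phenylmenthyl 3-hydroxypent-4-enoate (both carbinol epimers), via lithium enolate 12 (not isolated)
Conditions: LDA, THF, −78 °C; acrolein; AcOH quench
Reagents that add atoms: none
Why: Aldol 1,2-addition of a lithium ester enolate to acrolein, whose new carbinol centre may form as a mixture because it is erased in step 8.

**Step 8**
Reactants: 8 methyl (S)-2-[2-(benzyloxy)-4-bromo-5-methylphenyl]propanoate; 13 (+)-8-phenylmenthyl 3-hydroxypent-4-enoate
Product: 15 (+)-8-phenylmenthyl 5-{5-(benzyloxy)-4-[(S)-1-methoxy-1-oxopropan-2-yl]-2-methylphenyl}-3-oxopentanoate, via enol tautomer 14 (not isolated)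
Conditions: Pd(OAc)2 (5 mol %), P(o-tol)3 (10 mol %), NaHCO3, Bu4NCl, DMF, 90 °C
Reagents that add atoms: none
Why: Heck arylation of a secondary allylic alcohol, in which the aryl group adds to the terminal carbon, β-hydride elimination toward the carbinol C–H gives an enol that tautomerises to the ketone, both carbinol epimers converge on one β-keto ester, and hydrogen carbonate is too weak a base to epimerise C11.

**Step 9**
Reactants: 15 (+)-8-phenylmenthyl 5-{5-(benzyloxy)-4-[(S)-1-methoxy-1-oxopropan-2-yl]-2-methylphenyl}-3-oxopentanoate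
Product: 16 (+)-8-phenylmenthyl 5-{5-hydroxy-4-[(S)-1-methoxy-1-oxopropan-2-yl]-2-methylphenyl}-3-oxopentanoate
Conditions: H2 (1 atm), 10% Pd/C, EtOAc, rt; used directly
Reagents that add atoms: none
Why: Neutral hydrogenolysis of the benzyl aryl ether, which frees the phenol without acid, base or heat, so neither lactonisation nor epimerisation at C11 is expected.

**Step 10**
Reactants: 16 (+)-8-phenylmenthyl 5-{5-hydroxy-4-[(S)-1-methoxy-1-oxopropan-2-yl]-2-methylphenyl}-3-oxopentanoate
Product: 18 (+)-8-phenylmenthyl (1S,8aS)-7-[(S)-1-methoxy-1-oxopropan-2-yl]-8a-methyl-2,6-dioxo-1,2,3,4,6,8a-hexahydronaphthalene-1-carboxylate, via phenoxenium ion 17 (not isolated)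
Conditions: undivided cell, BDD anode, Pt cathode, constant current 5 mA cm−2, 2.2 F mol−1, Yb(OTf)3 (1 equiv), Bu4NPF6 (0.1 M), HFIP–CH2Cl2 4:1, 0 °C
Reagents that add atoms: none
Why: Proposed new method: anodic two-electron oxidation of the phenol (the most easily oxidised π system of 16) in base-free, non-nucleophilic HFIP should give phenoxenium ion 17, whose charge is largest at the methyl-bearing para carbon C5, and the Yb(III)-chelated enol of the β-keto ester attacks it through C4, the two protons set free being reduced to H2 at the cathode. The closest known reaction types are the anodic or iodine(III)-mediated para-dearomatisation of 4-alkylphenols by tethered carbon π-nucleophiles and the Mn(III)/Yb(OTf)3 oxidative cyclisation of 8-phenylmenthyl β-keto esters; new are the β-keto ester as nucleophile for a fused (not spiro) para closure and auxiliary control under electrolysis. Ring A (C1–C5, C10) closes in a 6-(enolendo) mode, exo to the C5–C6 π bond, through a chair in which C6 is equatorial and C14 axial. C5 (S) is controlled by the auxiliary: in the Yb chelate both carbonyl oxygens are syn, the cumyl phenyl ring stacks over the C4-Re face, C4 therefore bonds through its Si face, and the chair couples this face to one face of the planar cation. C4 (S) follows from the Z-chelate, which places C15 anti to C2 (equatorial, cis to C14), and is also expected to be the thermodynamic epimer of this enolisable centre. The step needs para (C5) over ortho (C9) attack, C- over O-attack and capture faster than proton loss from C14 or C11 (quinone methides): the first is secured by the charge distribution of the cation reinforced by the C14 methyl group, the second by Yb(III) tying up both oxygens and by the reversibility of O-attack in HFIP, the third by the absence of base and the short six-membered tether, which also leaves C11 untouched.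

**Step 11**
Reactants: 18 (+)-8-phenylmenthyl (1S,8aS)-7-[(S)-1-methoxy-1-oxopropan-2-yl]-8a-methyl-2,6-dioxo-1,2,3,4,6,8a-hexahydronaphthalene-1-carboxylate
Product: 20 methyl (1S,8aS)-7-[(S)-1-methoxy-1-oxopropan-2-yl]-8a-methyl-2,6-dioxo-1,2,3,4,6,8a-hexahydronaphthalene-1-carboxylate, via acylketene 19 (not isolated)
Conditions: MeOH–toluene 1:1, DMAP (0.3 equiv), sealed tube, 110 °C
Reagents that add atoms: methanol, CO
Why: DMAP-catalysed ester exchange of an enolisable β-keto ester, which runs by loss of the auxiliary alcohol to an acylketene and addition of excess methanol, so the neopentylic carbonyl need not be attacked directly, exchange at C12 is degenerate, and ketonisation returns C4 to its equatorial S configuration.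

**Step 12**
Reactants: 20 methyl (1S,8aS)-7-[(S)-1-methoxy-1-oxopropan-2-yl]-8a-methyl-2,6-dioxo-1,2,3,4,6,8a-hexahydronaphthalene-1-carboxylate
Product: 21 methyl (1S,2R,8aS)-2-hydroxy-7-[(S)-1-methoxy-1-oxopropan-2-yl]-8a-methyl-6-oxo-1,2,3,4,6,8a-hexahydronaphthalene-1-carboxylate
Conditions: NaBH4, MeOH–CH2Cl2 1:1, −78 to −40 °C
Reagents that add atoms: none
Why: Chemoselective borohydride reduction of a saturated ketone beside a much less reactive cross-conjugated dienone, in which the axial C14 methyl (1,3 to C3 in the rigid chair of ring A) blocks axial approach, so hydride should add equatorially from the face opposite the methyl and give the axial C3 alcohol (R), cis to C15 and C14.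

**Step 13**
Reactants: 21 methyl (1S,2R,8aS)-2-hydroxy-7-[(S)-1-methoxy-1-oxopropan-2-yl]-8a-methyl-6-oxo-1,2,3,4,6,8a-hexahydronaphthalene-1-carboxylate
Product: 22 methyl (1S,2R,4aS,8aS)-2-hydroxy-7-[(S)-1-methoxy-1-oxopropan-2-yl]-8a-methyl-6-oxo-1,2,3,4,4a,5,6,8a-octahydronaphthalene-1-carboxylate
Conditions: H2 (1 atm, stopped after 1 equiv uptake), 5% Pd/C, i-PrOH, rt
Reagents that add atoms: none
Why: Heterogeneous hydrogenation that, as with angular-methyl octalones and steroidal 1,4-dien-3-ones on palladium, should deliver hydrogen to C10 from the methyl face to give the cis-decalin (C10 S), helped by anchoring of the C3 hydroxyl on that face, while C6=C7 should react more slowly because C6 is neopentylic and the A1,3-locked C11 branch holds CH3 and CO2Me over both of its faces.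

**Step 14**
Reactants: 23 angelic acid
Product: 24 angelic 2,4,6-trichlorobenzoic anhydride
Conditions: 2,4,6-trichlorobenzoyl chloride, Et3N, toluene, rt; filtered and used as a solution
Reagents that add atoms: 2,4,6-trichlorobenzoyl chloride, O=C(Cl)c1c(Cl)cc(Cl)cc1Cl
Why: Mixed-anhydride formation as in the Yamaguchi esterification, which activates the acid without a nucleophilic catalyst and therefore should keep the Z double bond.

**Step 15**
Reactants: 22 methyl (1S,2R,4aS,8aS)-2-hydroxy-7-[(S)-1-methoxy-1-oxopropan-2-yl]-8a-methyl-6-oxo-1,2,3,4,4a,5,6,8a-octahydronaphthalene-1-carboxylate; 24 angelic 2,4,6-trichlorobenzoic anhydride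
Product: 25 target CNP0265265.1
Conditions: toluene, 80 °C, no DMAP
Reagents that add atoms: none
Why: Yamaguchi-type acylation of the secondary alcohol at the less hindered angeloyl carbonyl, run without nucleophilic catalyst to avoid Z to E isomerisation to the tiglate and without strong base to avoid E1cB loss of the β-acyloxy group or epimerisation at C4 and C11, with C3 retained because its C–O bond is not broken.

**Compound list**

1 | 3-bromo-4-methylphenol | Cc1ccc(O)cc1Br | starting material
2 | 5-bromo-2-iodo-4-methylphenol | Cc1cc(I)c(O)cc1Br | intermediate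
3 | 1-(benzyloxy)-5-bromo-2-iodo-4-methylbenzene | Cc1cc(I)c(OCc2ccccc2)cc1Br | intermediate
4 | (S)-4-benzyl-3-propanoyl-1,3-oxazolidin-2-one | CCC(=O)N1[C@@H](Cc2ccccc2)COC1=O | starting material
5 | (S)-4-benzyl-3-[(Z)-1-(trimethylsilyloxy)prop-1-enyl]-1,3-oxazolidin-2-one | C/C=C(\O[Si](C)(C)C)N1[C@@H](Cc2ccccc2)COC1=O | intermediate
6 | zinc bis[(Z)-enolate] of 4 (not isolated) | C/C=C(\[O-])N1[C@@H](Cc2ccccc2)COC1=O.C/C=C(\[O-])N1[C@@H](Cc2ccccc2)COC1=O.[Zn+2] | intermediate
7 | (S)-4-benzyl-3-{(S)-2-[2-(benzyloxy)-4-bromo-5-methylphenyl]propanoyl}-1,3-oxazolidin-2-one | O=C1OC[C@H](Cc2ccccc2)N1C(=O)[C@@H](C)c1cc(C)c(Br)cc1OCc1ccccc1 | intermediate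
8 | methyl (S)-2-[2-(benzyloxy)-4-bromo-5-methylphenyl]propanoate | COC(=O)[C@@H](C)c1cc(C)c(Br)cc1OCc1ccccc1 | intermediate
9 | (+)-8-phenylmenthol, (1S,2R,5S)-5-methyl-2-(2-phenylpropan-2-yl)cyclohexan-1-ol | O[C@H]1C[C@@H](C)CC[C@@H]1C(C)(C)c1ccccc1 | starting material
10 | (+)-8-phenylmenthyl acetate | CC(=O)O[C@H]1C[C@@H](C)CC[C@@H]1C(C)(C)c1ccccc1 | intermediate
11 | acrolein | C=CC=O | starting material
12 | lithium enolate of 10 (not isolated) | [Li+].C=C([O-])O[C@H]1C[C@@H](C)CC[C@@H]1C(C)(C)c1ccccc1 | intermediate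
13 | (+)-8-phenylmenthyl 3-hydroxypent-4-enoate, both carbinol epimers | C=CC(O)CC(=O)O[C@H]1C[C@@H](C)CC[C@@H]1C(C)(C)c1ccccc1 | intermediate
14 | enol tautomer of 15, 3-hydroxypent-3-enoate (not isolated) | COC(=O)[C@@H](C)c1cc(C)c(CC=C(O)CC(=O)O[C@H]2C[C@@H](C)CC[C@@H]2C(C)(C)c2ccccc2)cc1OCc1ccccc1 | intermediate
15 | (+)-8-phenylmenthyl 5-{5-(benzyloxy)-4-[(S)-1-methoxy-1-oxopropan-2-yl]-2-methylphenyl}-3-oxopentanoate | COC(=O)[C@@H](C)c1cc(C)c(CCC(=O)CC(=O)O[C@H]2C[C@@H](C)CC[C@@H]2C(C)(C)c2ccccc2)cc1OCc1ccccc1 | intermediate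
16 | (+)-8-phenylmenthyl 5-{5-hydroxy-4-[(S)-1-methoxy-1-oxopropan-2-yl]-2-methylphenyl}-3-oxopentanoate | COC(=O)[C@@H](C)c1cc(C)c(CCC(=O)CC(=O)O[C@H]2C[C@@H](C)CC[C@@H]2C(C)(C)c2ccccc2)cc1O | intermediate
17 | phenoxenium ion of 16, drawn as the C5 cation (not isolated) | COC(=O)[C@@H](C)C1=C[C+](C)C(CCC(=O)CC(=O)O[C@H]2C[C@@H](C)CC[C@@H]2C(C)(C)c2ccccc2)=CC1=O | intermediate
18 | (+)-8-phenylmenthyl (1S,8aS)-7-[(S)-1-methoxy-1-oxopropan-2-yl]-8a-methyl-2,6-dioxo-1,2,3,4,6,8a-hexahydronaphthalene-1-carboxylate | O=C1CCC2=CC(=O)C([C@H](C)C(=O)OC)=C[C@@]2(C)[C@@H]1C(=O)O[C@H]3C[C@@H](C)CC[C@@H]3C(C)(C)c4ccccc4 | intermediate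
19 | acylketene from 18, C4=C15=O (not isolated) | O=C1CCC2=CC(=O)C([C@H](C)C(=O)OC)=C[C@@]2(C)C1=C=O | intermediate
20 | methyl (1S,8aS)-7-[(S)-1-methoxy-1-oxopropan-2-yl]-8a-methyl-2,6-dioxo-1,2,3,4,6,8a-hexahydronaphthalene-1-carboxylate | O=C1CCC2=CC(=O)C([C@H](C)C(=O)OC)=C[C@@]2(C)[C@@H]1C(=O)OC | intermediate
21 | methyl (1S,2R,8aS)-2-hydroxy-7-[(S)-1-methoxy-1-oxopropan-2-yl]-8a-methyl-6-oxo-1,2,3,4,6,8a-hexahydronaphthalene-1-carboxylate | O[C@@H]1CCC2=CC(=O)C([C@H](C)C(=O)OC)=C[C@@]2(C)[C@@H]1C(=O)OC | intermediate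
22 | methyl (1S,2R,4aS,8aS)-2-hydroxy-7-[(S)-1-methoxy-1-oxopropan-2-yl]-8a-methyl-6-oxo-1,2,3,4,4a,5,6,8a-octahydronaphthalene-1-carboxylate (cis-decalin) | O[C@@H]1CC[C@H]2CC(=O)C([C@H](C)C(=O)OC)=C[C@@]2(C)[C@@H]1C(=O)OC | intermediate
23 | angelic acid, (Z)-2-methylbut-2-enoic acid | C/C=C(/C)C(=O)O | starting material
24 | angelic 2,4,6-trichlorobenzoic anhydride | C/C=C(/C)C(=O)OC(=O)c1c(Cl)cc(Cl)cc1Cl | intermediate
25 | methyl (1S,2R,4aS,8aS)-7-[(S)-1-methoxy-1-oxopropan-2-yl]-8a-methyl-2-[(Z)-2-methylbut-2-enoyloxy]-6-oxo-1,2,3,4,4a,5,6,8a-octahydronaphthalene-1-carboxylate | C/C=C(/C)C(=O)O[C@@H]1CC[C@H]2CC(=O)C([C@H](C)C(=O)OC)=C[C@@]2(C)[C@@H]1C(=O)OC | target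

**Step count**

Total step count: 15.
Longest linear sequence: 11 steps (1, 2, 4, 5, 8, 9, 10, 11, 12, 13, 15).

**Steps most likely to fail**

1. **Step 10 (anodic dearomatising cyclisation).**
   - What may go wrong: the enol may attack the unsubstituted ortho carbon C9 and the ring rearomatise; closure may occur through the enol oxygen; the cation may lose a proton from C14 or C11; or the auxiliary may shield the enol face too weakly.
   - Fallback: this uses known chemistry with reversed polarity, starting from the phenol F8, made as in steps 6–9 from 8-phenylmenthol, with the enantiomer chosen for the (1S,8aS) cyclisation product. Regitz diazo transfer (p-ABSA, Et3N, MeCN, 0 °C) would give the α-diazo-β-keto ester F1. Rh2(OAc)4 (CH2Cl2, rt) would then turn C4 into an electrophilic carbenoid that is attacked by the para carbon C5 of the free phenol. This is the known dearomatising aryl participation of diazo carbonyl compounds. Collapse of the adduct with an O-to-C4 proton shift and loss of nitrogen would give F9, and ester exchange as in step 11 rejoins the route at 20.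

2. **Step 13 (partial hydrogenation).**
   - What may go wrong: C6=C7 may be over-reduced, or hydrogen may be delivered from the face opposite the methyl group.
   - Fallback: this gives up chemoselectivity and restores the olefin afterwards, starting from 21. Exhaustive hydrogenation (H2, 4 atm, Pd/C, EtOAc) would give the saturated keto alcohol F2 as C7 epimers. Thermodynamic silylation (TMSI, HMDS, CH2Cl2) would give the C7=C8 silyl enol ether that is also silylated at the C3 oxygen, F3. Saegusa–Ito oxidation (Pd(OAc)2, MeCN) would give the C3-O-silylated enone F4. Mild methanolysis (citric acid, MeOH) rejoins the route at 22.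

3. **Step 11 (exchange of the auxiliary ester).**
   - What may go wrong: expulsion of the hindered alcohol may be slow; methanol may open ring A by a retro-Claisen reaction; or C11 may epimerise slowly at the temperature needed.
   - Fallback: this drops the auxiliary and separates diastereomers instead, starting from 8. Heck arylation of commercial methyl 3-hydroxypent-4-enoate under the conditions of step 8 would give the methyl β-keto ester benzyl ether F5. Hydrogenolysis as in step 9 would give the phenol F6. Electrolysis as in step 10 would give 20 together with its (1R,8aR) diastereomer F7. Because C11 is already fixed, the two products are diastereomers and can be separated by chromatography. The route is rejoined at 20.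

**Further compounds**

F1 | step 10 | 8-phenylmenthyl 2-diazo-5-{5-hydroxy-4-[(S)-1-methoxy-1-oxopropan-2-yl]-2-methylphenyl}-3-oxopentanoate (auxiliary stereocentres left unspecified in the SMILES of F1, F8 and F9) | COC(=O)[C@@H](C)c1cc(C)c(CCC(=O)C(=[N+]=[N-])C(=O)OC2CC(C)CCC2C(C)(C)c2ccccc2)cc1O
F2 | step 13 | methyl (1S,2R,4aS,8aR)-2-hydroxy-7-[(S)-1-methoxy-1-oxopropan-2-yl]-8a-methyl-6-oxodecahydronaphthalene-1-carboxylate, C7 epimers | O[C@@H]1CC[C@H]2CC(=O)C([C@H](C)C(=O)OC)C[C@@]2(C)[C@@H]1C(=O)OC
F3 | step 13 | C7=C8 trimethylsilyl enol ether and C3 trimethylsilyl ether of F2 | C[Si](C)(C)O[C@@H]1CC[C@H]2CC(O[Si](C)(C)C)=C([C@H](C)C(=O)OC)C[C@@]2(C)[C@@H]1C(=O)OC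
F4 | step 13 | C3 trimethylsilyl ether of 22 | C[Si](C)(C)O[C@@H]1CC[C@H]2CC(=O)C([C@H](C)C(=O)OC)=C[C@@]2(C)[C@@H]1C(=O)OC
F5 | step 11 | methyl 5-{5-(benzyloxy)-4-[(S)-1-methoxy-1-oxopropan-2-yl]-2-methylphenyl}-3-oxopentanoate | COC(=O)[C@@H](C)c1cc(C)c(CCC(=O)CC(=O)OC)cc1OCc1ccccc1
F6 | step 11 | methyl 5-{5-hydroxy-4-[(S)-1-methoxy-1-oxopropan-2-yl]-2-methylphenyl}-3-oxopentanoate | COC(=O)[C@@H](C)c1cc(C)c(CCC(=O)CC(=O)OC)cc1O
F7 | step 11 | methyl (1R,8aR)-7-[(S)-1-methoxy-1-oxopropan-2-yl]-8a-methyl-2,6-dioxo-1,2,3,4,6,8a-hexahydronaphthalene-1-carboxylate | O=C1CCC2=CC(=O)C([C@H](C)C(=O)OC)=C[C@]2(C)[C@H]1C(=O)OC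
F8 | step 10 | 8-phenylmenthyl 5-{5-hydroxy-4-[(S)-1-methoxy-1-oxopropan-2-yl]-2-methylphenyl}-3-oxopentanoate | COC(=O)[C@@H](C)c1cc(C)c(CCC(=O)CC(=O)OC2CC(C)CCC2C(C)(C)c2ccccc2)cc1O
F9 | step 10 | 8-phenylmenthyl (1S,8aS)-7-[(S)-1-methoxy-1-oxopropan-2-yl]-8a-methyl-2,6-dioxo-1,2,3,4,6,8a-hexahydronaphthalene-1-carboxylate | O=C1CCC2=CC(=O)C([C@H](C)C(=O)OC)=C[C@@]2(C)[C@@H]1C(=O)OC3CC(C)CCC3C(C)(C)c4ccccc4
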